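**Retrosynthetic overview**
- Last bond: a Stille coupling joins the ring-bound E-vinylstannane to a (2E,4E)-5-iodopentadienamide that already carries the aminocyclopentenone.
- The vinylstannane comes from a terminal alkyne. The ring enamide C–N bond comes from a copper-catalysed amidation of an α-iodoenone with (2E,4R)-2,4-dimethyloct-2-enamide.
- Both ring stereocentres come from one new step: catalytic enantioselective desymmetrisation of an achiral 4-alkynyl p-quinol by a boron-tethered oxa-Michael addition (cis-diol). The p-quinol comes from p-benzoquinone monoketal and a silylacetylide.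
- Side chains: Evans methylation and Wittig olefination give the amide; Takai iodo-olefination and acylation of the aminocyclopentenone give the dienamide.
- Rings: neither carbocycle is built (the six-membered ring comes from the quinone monoketal, the five-membered ring is bought). The only rings formed are the temporary boronate (new step) and then the acetonide, both opened again before the end.

Assumption: 2-amino-3-hydroxycyclopent-2-en-1-one hydrochloride and lithium (trimethylsilyl)acetylide (0.5 M in THF) are treated as catalogue items; selectivities quoted are expectations, not measured values.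

**Side-chain amide (steps 1–6)**

Step 1
Reactants: 1 (R)-4-benzyl-1,3-oxazolidin-2-one; 2 hexanoyl chloride
Product: 3 (R)-4-benzyl-3-hexanoyl-1,3-oxazolidin-2-one
Conditions: Et3N, DMAP (cat.), CH2Cl2, 0 °C → rt
Reagents that add atoms: none
Why: DMAP-catalysed N-acylation of the oxazolidinone by the acid chloride, with Et3N taking up HCl; the existing stereocentre is untouched.

Step 2
Reactants: 3
Product: 5 (R)-4-benzyl-3-[(R)-2-methylhexanoyl]-1,3-oxazolidin-2-one, via sodium enolate 4 (not isolated)
Conditions: NaN(SiMe3)2, THF, −78 °C; then MeI, −78 → −40 °C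
Reagents that add atoms: iodomethane, CI
Why: Evans asymmetric alkylation: the chelated Z-enolate is methylated on the face away from the benzyl group, which sets the side-chain stereocentre as R (dr expected ≥ 95:5, minor isomer removed by chromatography).

Step 3
Reactants: 5
Product: 6 (R)-2-methylhexan-1-ol
Conditions: LiBH4, H2O (1 equiv), Et2O, 0 °C
Reagents that add atoms: none
Why: Reductive auxiliary cleavage: hydride attacks the exocyclic imide carbonyl selectively and gives the primary alcohol without epimerisation.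

Step 4
Reactants: 6; 7 ethyl 2-(triphenylphosphoranylidene)propanoate
Product: 9 ethyl (2E,4R)-2,4-dimethyloct-2-enoate, via (R)-2-methylhexanal 8 (not isolated)
Conditions: Dess–Martin periodinane, CH2Cl2, 0 °C → rt; then 7, rt
Reagents that add atoms: none
Why: Dess–Martin oxidation followed in the same flask by Wittig olefination with the stabilised α-methyl ylide, which is E-selective (> 95:5) and avoids isolating the volatile, epimerisable α-branched aldehyde.

Step 5
Reactants: 9
Product: 10 (2E,4R)-2,4-dimethyloct-2-enoic acid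
Conditions: LiOH·H2O, THF/MeOH/H2O, 50 °C; then 1 M HCl
Reagents that add atoms: lithium hydroxide, [Li+].[OH-]
Why: Ester saponification; the γ-stereocentre is not acidic enough to epimerise under hydroxide.

Step 6
Reactants: 10
Product: 12 (2E,4R)-2,4-dimethyloct-2-enamide, via acyl imidazole 11 (not isolated)
Conditions: 1,1′-carbonyldiimidazole, THF, rt; then 28% aq. NH3, 0 °C → rt
Reagents that add atoms: ammonia, N
Why: Amide formation by activation as the acyl imidazole and ammonolysis, with no risk to the olefin geometry or the stereocentre.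

**Iododienamide (steps 7–9)**

Step 7
Reactants: 13 ethyl (E)-4-oxobut-2-enoate
Product: 14 ethyl (2E,4E)-5-iodopenta-2,4-dienoate
Conditions: CrCl2, CHI3, THF, 0 °C
Reagents that add atoms: iodoform, IC(I)I
Why: Takai olefination: the geminal dichromium carbenoid adds only to the aldehyde and eliminates to the E-vinyl iodide (E/Z expected ≥ 8:1, minor isomer removed by chromatography).

Step 8
Reactants: 14
Product: 15 (2E,4E)-5-iodopenta-2,4-dienoic acid
Conditions: LiOH·H2O, THF/H2O, 0 °C → rt; then 1 M HCl
Reagents that add atoms: lithium hydroxide, [Li+].[OH-]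
Why: Mild saponification; the vinyl iodide and the diene geometry are stable to cold aqueous hydroxide.

Step 9
Reactants: 15; 16 2-amino-3-hydroxycyclopent-2-en-1-one hydrochloride
Product: 18 (2E,4E)-N-(2-hydroxy-5-oxocyclopent-1-en-1-yl)-5-iodopenta-2,4-dienamide, via acid chloride 17 (not isolated)
Conditions: (COCl)2, DMF (cat.), CH2Cl2, 0 °C → rt, evaporate; then 16, Et3N, DMF, 0 °C → rt
Reagents that add atoms: none
Why: Amide coupling through the acid chloride, the usual way this amino-enol unit is attached to polyenoic acids.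

**Core and endgame (steps 10–17)**

Step 10
Reactants: 19 4,4-dimethoxycyclohexa-2,5-dien-1-one; 20 lithium (trimethylsilyl)acetylide
Product: 22 4-hydroxy-4-[(trimethylsilyl)ethynyl]cyclohexa-2,5-dien-1-one, via ketal carbinol 21 (not isolated)
Conditions: THF, −78 °C; then 1 M aq. HCl, THF, 0 °C → rt
Reagents that add atoms: water, O
Why: 1,2-Addition of the lithium acetylide to the dienone carbonyl, then acid hydrolysis of the dimethyl ketal, gives the achiral (mirror-symmetric) p-quinol.

Step 11
Reactants: 22
Product: 24 (4R,5R)-4,5-dihydroxy-4-[(trimethylsilyl)ethynyl]cyclohex-2-en-1-one, via phenylboronate 23 (not isolated)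
Conditions: PhB(OH)2 (1.2 equiv), quinine- or quinidine-derived 3,5-(CF3)2C6H3-thiourea catalyst (10 mol%, pseudoenantiomer giving the 4R,5R diol), 4 Å molecular sieves, toluene, 0 °C → rt; then 30% aq. H2O2, NaH2PO4/Na2HPO4 buffer (pH 7), THF, 0 °C
Reagents that add atoms: phenylboronic acid, OB(O)c1ccccc1
Why: Proposed new method: a catalytic enantioselective desymmetrising boron-tethered oxa-Michael addition on a p-quinol — PhB(OH)2 reversibly esterifies the tertiary hydroxyl to a boronic acid hemiester, the quinuclidine nitrogen of the catalyst binds boron and so raises the nucleophilicity of the remaining B–OH oxygen while the thiourea hydrogen-bonds the dienone carbonyl, and this two-point binding in the chiral pocket lets the oxygen add (5-exo) to only one of the two enantiotopic β-carbons; the five-membered boronate forces the new C5–O bond cis to the C4–O bond, so both ring stereocentres (4R,5R) are set in one event, and buffered peroxide then cleaves the B–C and B–O bonds without touching the C–O bonds; the closest known reaction types are the amine–thiourea-catalysed boronic acid hemiester oxa-Michael addition to acyclic γ-hydroxy enones (face selection on one enone) and the chiral-acid-catalysed acetalisation/oxa-Michael desymmetrisation of p-quinols with aldehydes, whereas differentiation of the two enone arms of a cross-conjugated 4-alkynyl p-quinol through a boron tether has not been shown.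

Step 12
Reactants: 24
Product: 25 (4R,5R)-4,5-(isopropylidenedioxy)-4-[(trimethylsilyl)ethynyl]cyclohex-2-en-1-one
Conditions: 2,2-dimethoxypropane, PPTS (cat.), CH2Cl2, rt
Reagents that add atoms: 2,2-dimethoxypropane, COC(C)(C)OC
Why: Acid-catalysed acetonide formation, possible only because the two hydroxyls are cis, masks the β-hydroxy ketone for the basic steps that follow.

Step 13
Reactants: 25
Product: 26 (4R,5R)-2-iodo-4,5-(isopropylidenedioxy)-4-[(trimethylsilyl)ethynyl]cyclohex-2-en-1-one
Conditions: I2, pyridine, CH2Cl2, 0 °C → rt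
Reagents that add atoms: iodine, II
Why: Johnson α-iodination of an enone (pyridine conjugate addition, iodination, elimination) puts iodine on the only enone α-carbon; the silylalkyne and acetonide are inert to I2/pyridine.

Step 14
Reactants: 26; 12
Product: 27 (2E,4R)-N-[(3R,4R)-3,4-(isopropylidenedioxy)-6-oxo-3-[(trimethylsilyl)ethynyl]cyclohex-1-en-1-yl]-2,4-dimethyloct-2-enamide
Conditions: CuI (20 mol%), N,N′-dimethylethylenediamine (40 mol%), K2CO3, toluene, 60 °C
Reagents that add atoms: none
Why: Goldberg-type copper-catalysed amidation of a vinyl iodide (Buchwald diamine conditions) joins the primary amide to the activated α-iodoenone with the double bond kept in place; the silyl group stops the alkyne from forming a copper acetylide.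

Step 15
Reactants: 27
Product: 29 (2E,4R)-N-[(3R,4R)-3-ethynyl-3,4-dihydroxy-6-oxocyclohex-1-en-1-yl]-2,4-dimethyloct-2-enamide, via ethynyl acetonide 28 (not isolated)
Conditions: K2CO3 (0.2 equiv), MeOH, 0 °C; then 2 M aq. HCl to pH 1, rt
Reagents that add atoms: none
Why: Base-catalysed methanolysis of the alkynyl C–Si bond, then acid hydrolysis of the acetonide; both are done before the acid- and light-sensitive triene exists.

Step 16
Reactants: 29
Product: 30 (2E,4R)-N-[(3R,4R)-3,4-dihydroxy-6-oxo-3-[(E)-2-(tributylstannyl)ethenyl]cyclohex-1-en-1-yl]-2,4-dimethyloct-2-enamide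
Conditions: Bu3SnH (1.2 equiv, slow addition), PdCl2(PPh3)2 (5 mol%), THF, −20 → 0 °C
Reagents that add atoms: tributyltin hydride, CCCC[SnH](CCCC)CCCC
Why: Palladium-catalysed syn-hydrostannylation of the terminal alkyne; the quaternary propargylic carbon steers tin to the terminal carbon and syn addition gives the E-vinylstannane.

Step 17
Reactants: 30; 18
Product: 31 (2E,4R)-N-[(3S,4R)-3,4-dihydroxy-3-[(1E,3E,5E)-7-[(2-hydroxy-5-oxocyclopent-1-en-1-yl)amino]-7-oxohepta-1,3,5-trien-1-yl]-6-oxocyclohex-1-en-1-yl]-2,4-dimethyloct-2-enamide (CNP0154433.2)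
Conditions: PdCl2(MeCN)2 (10 mol%), DMF, rt, dark, argon
Reagents that add atoms: none
Why: Stille coupling of the E-vinylstannane with the E,E-iododiene goes with retention at both partners under neutral, phosphine-free conditions that tolerate the free diol, enol and N–H groups, and completes the all-E triene (the carbinol label changes from R to S only through CIP priorities, not geometry).

**Compound list**
1 | (R)-4-benzyl-1,3-oxazolidin-2-one | O=C1N[C@H](Cc2ccccc2)CO1 | starting material
2 | hexanoyl chloride | CCCCCC(Cl)=O | starting material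
3 | (R)-4-benzyl-3-hexanoyl-1,3-oxazolidin-2-one | CCCCCC(=O)N1[C@H](Cc2ccccc2)COC1=O | intermediate
4 | sodium (Z)-enolate of 3 | CCCC/C=C(\[O-])N1[C@H](Cc2ccccc2)COC1=O.[Na+] | intermediate (not isolated)
5 | (R)-4-benzyl-3-[(R)-2-methylhexanoyl]-1,3-oxazolidin-2-one | CCCC[C@@H](C)C(=O)N1[C@H](Cc2ccccc2)COC1=O | intermediate
6 | (R)-2-methylhexan-1-ol | CCCC[C@@H](C)CO | intermediate
7 | ethyl 2-(triphenylphosphoranylidene)propanoate | CCOC(=O)C(C)=P(c1ccccc1)(c1ccccc1)c1ccccc1 | starting material
8 | (R)-2-methylhexanal | CCCC[C@@H](C)C=O | intermediate (not isolated)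
9 | ethyl (2E,4R)-2,4-dimethyloct-2-enoate | CCCC[C@@H](C)/C=C(\C)C(=O)OCC | intermediate
10 | (2E,4R)-2,4-dimethyloct-2-enoic acid | CCCC[C@@H](C)/C=C(\C)C(=O)O | intermediate
11 | (2E,4R)-1-(imidazol-1-yl)-2,4-dimethyloct-2-en-1-one | CCCC[C@@H](C)/C=C(\C)C(=O)n1ccnc1 | intermediate (not isolated)
12 | (2E,4R)-2,4-dimethyloct-2-enamide | CCCC[C@@H](C)/C=C(\C)C(N)=O | intermediate
13 | ethyl (E)-4-oxobut-2-enoate | CCOC(=O)/C=C/C=O | starting material
14 | ethyl (2E,4E)-5-iodopenta-2,4-dienoate | CCOC(=O)/C=C/C=C/I | intermediate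
15 | (2E,4E)-5-iodopenta-2,4-dienoic acid | OC(=O)/C=C/C=C/I | intermediate
16 | 2-amino-3-hydroxycyclopent-2-en-1-one hydrochloride | NC1=C(O)CCC1=O.Cl | starting material
17 | (2E,4E)-5-iodopenta-2,4-dienoyl chloride | ClC(=O)/C=C/C=C/I | intermediate (not isolated)
18 | (2E,4E)-N-(2-hydroxy-5-oxocyclopent-1-en-1-yl)-5-iodopenta-2,4-dienamide | O=C(/C=C/C=C/I)NC1=C(O)CCC1=O | intermediate
19 | 4,4-dimethoxycyclohexa-2,5-dien-1-one | COC1(OC)C=CC(=O)C=C1 | starting material
20 | lithium (trimethylsilyl)acetylide | [Li]C#C[Si](C)(C)C | starting material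
21 | 4,4-dimethoxy-1-[(trimethylsilyl)ethynyl]cyclohexa-2,5-dien-1-ol | COC1(OC)C=CC(O)(C#C[Si](C)(C)C)C=C1 | intermediate (not isolated)
22 | 4-hydroxy-4-[(trimethylsilyl)ethynyl]cyclohexa-2,5-dien-1-one | O=C1C=CC(O)(C#C[Si](C)(C)C)C=C1 | intermediate
23 | cis-fused phenylboronate (2-phenyl-1,3,2-dioxaborolane across O4 and O5) of 24 | O=C1C=C[C@@](O2)(C#C[Si](C)(C)C)[C@H](OB2c3ccccc3)C1 | intermediate (not isolated)
24 | (4R,5R)-4,5-dihydroxy-4-[(trimethylsilyl)ethynyl]cyclohex-2-en-1-one | O=C1C=C[C@@](O)(C#C[Si](C)(C)C)[C@H](O)C1 | intermediate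
25 | (4R,5R)-4,5-(isopropylidenedioxy)-4-[(trimethylsilyl)ethynyl]cyclohex-2-en-1-one | O=C1C=C[C@@](O2)(C#C[Si](C)(C)C)[C@H](OC2(C)C)C1 | intermediate
26 | (4R,5R)-2-iodo-4,5-(isopropylidenedioxy)-4-[(trimethylsilyl)ethynyl]cyclohex-2-en-1-one | O=C1C(I)=C[C@@](O2)(C#C[Si](C)(C)C)[C@H](OC2(C)C)C1 | intermediate
27 | (2E,4R)-N-[(3R,4R)-3,4-(isopropylidenedioxy)-6-oxo-3-[(trimethylsilyl)ethynyl]cyclohex-1-en-1-yl]-2,4-dimethyloct-2-enamide | CCCC[C@@H](C)/C=C(\C)C(=O)NC1=C[C@@](O2)(C#C[Si](C)(C)C)[C@H](OC2(C)C)CC1=O | intermediate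
28 | (2E,4R)-N-[(3R,4R)-3-ethynyl-3,4-(isopropylidenedioxy)-6-oxocyclohex-1-en-1-yl]-2,4-dimethyloct-2-enamide | CCCC[C@@H](C)/C=C(\C)C(=O)NC1=C[C@@](O2)(C#C)[C@H](OC2(C)C)CC1=O | intermediate (not isolated)
29 | (2E,4R)-N-[(3R,4R)-3-ethynyl-3,4-dihydroxy-6-oxocyclohex-1-en-1-yl]-2,4-dimethyloct-2-enamide | CCCC[C@@H](C)/C=C(\C)C(=O)NC1=C[C@@](O)(C#C)[C@H](O)CC1=O | intermediate
30 | (2E,4R)-N-[(3R,4R)-3,4-dihydroxy-6-oxo-3-[(E)-2-(tributylstannyl)ethenyl]cyclohex-1-en-1-yl]-2,4-dimethyloct-2-enamide | CCCC[C@@H](C)/C=C(\C)C(=O)NC1=C[C@@](O)(/C=C/[Sn](CCCC)(CCCC)CCCC)[C@H](O)CC1=O | intermediate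
31 | (2E,4R)-N-[(3S,4R)-3,4-dihydroxy-3-[(1E,3E,5E)-7-[(2-hydroxy-5-oxocyclopent-1-en-1-yl)amino]-7-oxohepta-1,3,5-trien-1-yl]-6-oxocyclohex-1-en-1-yl]-2,4-dimethyloct-2-enamide | CCCC[C@@H](C)/C=C(\C)C(=O)NC1=C[C@@](O)(/C=C/C=C/C=C/C(=O)NC2=C(O)CCC2=O)[C@H](O)CC1=O | target

**Totals**
Total steps: 17. Longest linear sequence: 10 steps (1, 2, 3, 4, 5, 6, 14, 15, 16, 17). The core branch is 8 steps (10–17) and the dienamide branch is 3 steps plus the final coupling.

**Three steps most likely to fail**

Step 11 (the proposed new step). The risks are low enantioselectivity, slow hemiester formation at the hindered tertiary carbinol, and retro-oxa-Michael back to achiral 22 during work-up. Which pseudoenantiomer of the catalyst gives the (4R,5R) series is not asserted. The fallback uses known chemistry and sets out from 22. A chiral BINOL-derived phosphoric acid (the 3,3′-bis(2,4,6-triisopropylphenyl) member, enantiomer chosen by the observed sense) catalyses the acetalisation/oxa-Michael cascade of 22 with acetaldehyde in CH2Cl2 over 4 Å sieves. This gives the cis-fused ethylidene acetal (4R,5R)-4,5-[(S)-ethylidenedioxy]-4-[(trimethylsilyl)ethynyl]cyclohex-2-en-1-one F1, in which the hemiacetal tether again enforces the cis-diol. Aqueous trifluoroacetic acid at 0 °C → rt then hydrolyses the acetal, and the route is rejoined at 24.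

Step 14 (copper-catalysed amidation). The risks are base-induced E1cB opening of the β-alkoxy ketone with loss of acetone, partial desilylation followed by copper acetylide chemistry, and slow coupling of the α-branched primary enamide. The fallback sets out from 26 and makes the C–N bond with azide, then builds the amide by acylation. Copper-catalysed azidation (NaN3, CuI, sodium ascorbate, N,N′-dimethylethylenediamine, EtOH/H2O, rt) gives (4R,5R)-2-azido-4,5-(isopropylidenedioxy)-4-[(trimethylsilyl)ethynyl]cyclohex-2-en-1-one F2. Staudinger reaction with PPh3 in THF gives the iminophosphorane F3, and added water hydrolyses it to the 2-amino enone F4. N-acylation with (2E,4R)-2,4-dimethyloct-2-enoyl chloride F5 (from acid 10 with oxalyl chloride) and pyridine in CH2Cl2 at 0 °C rejoins the route at 27.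

Step 16 (hydrostannylation). The risks are competing tin hydride conjugate reduction of the enone, formation of the internal (α) stannane, and protodestannylation of the polar product on silica. The fallback sets out from 29 and avoids tin altogether. Lindlar semi-hydrogenation (H2, Pd/CaCO3/Pb(OAc)2, quinoline, EtOAc) gives the vinyl carbinol (2E,4R)-N-[(3S,4R)-3-ethenyl-3,4-dihydroxy-6-oxocyclohex-1-en-1-yl]-2,4-dimethyloct-2-enamide F6. A silver-promoted Heck reaction of F6 with 18 (Pd(OAc)2, Ag2CO3, DMF, rt → 40 °C) then closes the triene. Insertion places the dienyl group on the terminal carbon, and the only available β-hydride elimination gives the E olefin, so the route is rejoined directly at 31.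

Further compounds
F1 | step 11 | (4R,5R)-4,5-[(S)-ethylidenedioxy]-4-[(trimethylsilyl)ethynyl]cyclohex-2-en-1-one (methyl exo) | O=C1C=C[C@@](O2)(C#C[Si](C)(C)C)[C@H](O[C@@H]2C)C1
F2 | step 14 | (4R,5R)-2-azido-4,5-(isopropylidenedioxy)-4-[(trimethylsilyl)ethynyl]cyclohex-2-en-1-one | O=C1C(N=[N+]=[N-])=C[C@@](O2)(C#C[Si](C)(C)C)[C@H](OC2(C)C)C1
F3 | step 14 | (4R,5R)-4,5-(isopropylidenedioxy)-2-[(triphenylphosphoranylidene)amino]-4-[(trimethylsilyl)ethynyl]cyclohex-2-en-1-one | O=C1C(N=P(c3ccccc3)(c3ccccc3)c3ccccc3)=C[C@@](O2)(C#C[Si](C)(C)C)[C@H](OC2(C)C)C1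
F4 | step 14 | (4R,5R)-2-amino-4,5-(isopropylidenedioxy)-4-[(trimethylsilyl)ethynyl]cyclohex-2-en-1-one | NC1=C[C@@](O2)(C#C[Si](C)(C)C)[C@H](OC2(C)C)CC1=O
F5 | step 14 | (2E,4R)-2,4-dimethyloct-2-enoyl chloride | CCCC[C@@H](C)/C=C(\C)C(Cl)=O
F6 | step 16 | (2E,4R)-N-[(3S,4R)-3-ethenyl-3,4-dihydroxy-6-oxocyclohex-1-en-1-yl]-2,4-dimethyloct-2-enamide | CCCC[C@@H](C)/C=C(\C)C(=O)NC1=C[C@@](O)(C=C)[C@H](O)CC1=O
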